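**Assumption:** the target SMILES has no stereocentre and no specified axis, so the compound is made as drawn and no stereocontrol is needed. The route is designed from known reaction classes and has not been run.

## Retrosynthetic overview

1. Target 8 comes from sixfold electrophilic bromination of 1,1'-dimethyl-2,2'-bipyrrole 7.
2. 7 comes from N-methylation of 1-methyl-2,2'-bipyrrole 6, which comes from dehydrogenation of pyrroline 5.
3. 5 comes from ring closure of γ-amino ketone 4, released by hydrolysis and decarboxylation of β-keto lactam 3.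
4. 3 comes from a crossed Claisen condensation of pyrrole ester 1 with N-vinylpyrrolidinone 2; this forms the C2'–C3' bond and joins the two fragments.
5. Ring order: ring A (the N-methylpyrrole) is bought intact; ring B is closed as a 1-pyrroline in step 2 and aromatised in step 3.

## Route

**Step 1**
Reactants: 1 methyl 1-methyl-1H-pyrrole-2-carboxylate; 2 1-ethenylpyrrolidin-2-one (N-vinylpyrrolidinone)
Product: 3 1-ethenyl-3-(1-methyl-1H-pyrrole-2-carbonyl)pyrrolidin-2-one (racemic, used crude)
Conditions: NaH (1.5 equiv), THF, reflux, 3–6 h; then cold 1 M HCl to pH 5–6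
Reagents that add atoms: none
Why: Crossed Claisen condensation in which the lactam enolate of 2 (the only enolisable partner) acylates on the non-enolisable ester 1 and deprotonation of the β-keto lactam product drives the equilibrium; the new C3 stereocentre is racemic and is destroyed in step 2.

**Step 2**
Reactants: 3 1-ethenyl-3-(1-methyl-1H-pyrrole-2-carbonyl)pyrrolidin-2-one
Product: 5 5-(1-methyl-1H-pyrrol-2-yl)-3,4-dihydro-2H-pyrrole, via amino ketone 4 (not isolated)
Conditions: 6 M HCl, reflux, 6–12 h (acetaldehyde distilled off); then aq. NaOH to pH > 12, 0 °C → rt, CH2Cl2 extraction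
Reagents that add atoms: none
Why: Acid hydrolysis of the enamide and the lactam followed by β-keto acid decarboxylation gives the γ-amino ketone, which on basification condenses intramolecularly to the five-membered cyclic imine (the N-vinylpyrrolidinone route to 2-aryl-1-pyrrolines), while the 2-acyl group deactivates the pyrrole towards acid-induced oligomerisation.

**Step 3**
Reactants: 5 5-(1-methyl-1H-pyrrol-2-yl)-3,4-dihydro-2H-pyrrole
Product: 6 1-methyl-1H,1'H-2,2'-bipyrrole
Conditions: 10% Pd on carbon (10 wt%), di-n-hexyl ether (or mesitylene), reflux, N2 sweep, 12–24 h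
Reagents that add atoms: none
Why: Catalytic dehydrogenation of the 2-(pyrrol-2-yl)-1-pyrroline is driven by aromatisation of ring B and removal of H2 in the gas stream, the classical way to the parent 2,2'-bipyrrole.

**Step 4**
Reactants: 6 1-methyl-1H,1'H-2,2'-bipyrrole
Product: 7 1,1'-dimethyl-1H,1'H-2,2'-bipyrrole
Conditions: NaH (1.2 equiv), DMF, 0 °C; MeI (1.2 equiv), 0 °C → rt
Reagents that add atoms: iodomethane, CI
Why: Deprotonation of the single N–H and SN2 N-alkylation of the pyrrolide in a polar aprotic solvent, which gives N- over C-methylation.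

**Step 5**
Reactants: 7 1,1'-dimethyl-1H,1'H-2,2'-bipyrrole
Product: 8 3,3',4,4',5,5'-hexabromo-1,1'-dimethyl-1H,1'H-2,2'-bipyrrole
Conditions: NBS (6.3 equiv, in portions), THF, −78 °C → rt, dark, N2
Reagents that add atoms: N-bromosuccinimide, O=C1CCC(=O)N1Br
Why: Exhaustive electrophilic aromatic bromination of the electron-rich bipyrrole fills all six free ring positions (α first, the hindered 3,3' last), and no stereocentre is created.

## Compound list

1 | methyl 1-methyl-1H-pyrrole-2-carboxylate | COC(=O)c1cccn1C | starting material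
2 | 1-ethenylpyrrolidin-2-one | C=CN1CCCC1=O | starting material
3 | 1-ethenyl-3-(1-methyl-1H-pyrrole-2-carbonyl)pyrrolidin-2-one (racemic) | C=CN1CCC(C(=O)c2cccn2C)C1=O | intermediate
4 | 4-amino-1-(1-methyl-1H-pyrrol-2-yl)butan-1-one (present as its hydrochloride in the acid, not isolated) | Cn1cccc1C(=O)CCCN | intermediate
5 | 5-(1-methyl-1H-pyrrol-2-yl)-3,4-dihydro-2H-pyrrole | Cn1cccc1C1=NCCC1 | intermediate
6 | 1-methyl-1H,1'H-2,2'-bipyrrole | Cn1cccc1-c1ccc[nH]1 | intermediate
7 | 1,1'-dimethyl-1H,1'H-2,2'-bipyrrole | Cn1cccc1-c1cccn1C | intermediate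
8 | 3,3',4,4',5,5'-hexabromo-1,1'-dimethyl-1H,1'H-2,2'-bipyrrole | Cn1c(Br)c(Br)c(Br)c1-c1c(Br)c(Br)c(Br)n1C | target

## Summary

Total step count: 5. Longest linear sequence: 5 steps (1 → 3 → 5 → 6 → 7 → 8).

## Steps most likely to fail, with fallbacks

**Step 1 (Claisen condensation).** Ester 1 is a vinylogous carbamate and a weak electrophile, so the condensation may stall. The fallback sets out from 1 and comes back at 7, bypassing 3 to 6. Ester 1 is treated with MeNH(OMe)·HCl and iPrMgCl (THF, −20 → 0 °C) to give N-methoxy-N,1-dimethyl-1H-pyrrole-2-carboxamide F1. Commercial [2-(1,3-dioxolan-2-yl)ethyl]magnesium bromide (THF, 0 °C → rt) adds once to give 3-(1,3-dioxolan-2-yl)-1-(1-methyl-1H-pyrrol-2-yl)propan-1-one F2. The acetal is opened with 1 M HCl/THF (rt) to 4-(1-methyl-1H-pyrrol-2-yl)-4-oxobutanal F3. Paal–Knorr condensation with MeNH2 (2 M in MeOH, AcOH, 50 °C) then closes ring B directly as the N-methylpyrrole 7.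

**Step 3 (catalytic dehydrogenation).** High temperature and a moderate-yielding aromatisation make this the weakest step. The fallback sets out from 5 and comes back at 6, replacing dehydrogenation by α-functionalisation and elimination. Imine 5 is deprotonated at C4 with LiN(iPr)2 (THF, −78 °C) and the 1-azaallyl anion is trapped with PhSeBr to give 5-(1-methyl-1H-pyrrol-2-yl)-4-(phenylselanyl)-3,4-dihydro-2H-pyrrole F4 (racemic). Oxidation with NaIO4 (NaHCO3, MeOH/H2O, 0 °C) gives 5-(1-methyl-1H-pyrrol-2-yl)-4-(phenylseleninyl)-3,4-dihydro-2H-pyrrole F5. This undergoes syn-elimination at rt to 5-(1-methyl-1H-pyrrol-2-yl)-2H-pyrrole F6, which tautomerises (trace Et3N) to the 1H-pyrrole 6.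

**Step 5 (sixfold bromination).** The electron-rich bipyrrole may be oxidised by NBS, or bromination may stop short at the hindered 3,3' positions. The fallback sets out from 7 and comes back at 8, using ipso-halodemetalation in place of direct substitution. Bipyrrole 7 is permercurated with Hg(OAc)2 (6.5 equiv, EtOH/AcOH, 60 °C) to 3,3',4,4',5,5'-hexakis(acetoxymercurio)-1,1'-dimethyl-1H,1'H-2,2'-bipyrrole F7. This is filtered off and treated with Br2 (6.5 equiv, AcOH/CHCl3, 0 °C → rt) to replace every C–Hg bond by C–Br and give 8. The organomercurial is highly toxic and needs strict containment.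

## Further compounds

F1 | step 1 | N-methoxy-N,1-dimethyl-1H-pyrrole-2-carboxamide | CON(C)C(=O)c1cccn1C
F2 | step 1 | 3-(1,3-dioxolan-2-yl)-1-(1-methyl-1H-pyrrol-2-yl)propan-1-one | Cn1cccc1C(=O)CCC1OCCO1
F3 | step 1 | 4-(1-methyl-1H-pyrrol-2-yl)-4-oxobutanal | Cn1cccc1C(=O)CCC=O
F4 | step 3 | 5-(1-methyl-1H-pyrrol-2-yl)-4-(phenylselanyl)-3,4-dihydro-2H-pyrrole (racemic) | Cn1cccc1C1=NCCC1[Se]c1ccccc1
F5 | step 3 | 5-(1-methyl-1H-pyrrol-2-yl)-4-(phenylseleninyl)-3,4-dihydro-2H-pyrrole | Cn1cccc1C1=NCCC1[Se](=O)c1ccccc1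
F6 | step 3 | 5-(1-methyl-1H-pyrrol-2-yl)-2H-pyrrole | Cn1cccc1C1=NCC=C1
F7 | step 5 | 3,3',4,4',5,5'-hexakis(acetoxymercurio)-1,1'-dimethyl-1H,1'H-2,2'-bipyrrole | Cn1c([Hg]OC(C)=O)c([Hg]OC(C)=O)c([Hg]OC(C)=O)c1-c1c([Hg]OC(C)=O)c([Hg]OC(C)=O)c([Hg]OC(C)=O)n1C
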